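How much Z stood at 25 s was my first question: L turns over through steps that consume Z.

L 10 mM; Z 50.0 mM; time 25 s

    L + Z + Q → D + 2 Q (k1 = 470 M⁻² s⁻¹)
    L + Z → D + Q (k2 = 0.12 M⁻¹ s⁻¹)
    G ⇌ D, rate k3*(cs3 - [D]) while solid is left; crystals form when [D] > cs3 (cs3 = 6.0 mM, k3 = 4.4 s⁻¹)
    2 Z → Z2 (k4 = 1.7 M⁻¹ s⁻¹)

1. D and G together at 25 s, in percent of the L charged
2. the change that raises the amount of D and G together at 25 s, in percent of the L charged most ("none" if none brings more than 2 percentage points) (midnight / autumn / dawn / none)
3. amount of D and G together at 25 s, in percent of the L charged, after autumn

- midnight: doubling the solubility in step 3, all else as stated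
- autumn: doubling the amount of Z, all else as stated
- dawn: doubling the dissolution coefficient of step 3, all else as stated

- for D the G are counted in
- a step written with two of one species runs at k times the square of its concentration and takes two of it each time
- as a solid, counted per litre of solution: G
- run time (flask): 25 s

At the charge in the flask, each Z passed into Z2 at 0.170 s⁻¹ and into D by the plain route at 0.001200 s⁻¹, so I left L out of my curve of [Z]. The dimerisation curve then gave 9.52 mM of Z at 25 s.

Next, when does Q matter? The catalysed route overtakes the plain one once [Q] passes 0.255 mM, and that is less than the L charged: this is autocatalysis, with the plain route as its seed.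

So what clock does L obey? It is the Z exposure, the integral of [Z] over time: on the dimerisation curve, the logarithm of charged [Z] over remaining [Z], divided by twice the dimerisation constant. In the flask it came to 0.488 M·s. The ratio of [Q] plus seed to remaining [L] grows exponentially with exposure, by an exponent of 2.35, which gave me 19.1% of the L charged as D. At that end of my curve, dimerisation still used Z 3.93 times as fast as the two routes to D together.

Autumn, with Z doubled, raised my exposure to 0.662 M·s, and the same reckoning gave 36.7%. That put [D] at 3.67 mM, still below the solubility, so I expected nothing from midnight or dawn.

The forecast gave 18.5% (17% to 20%), autumn as the best change and 35.5% (32.5% to 38%), holding that “only the time-integrated Z matters”.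

The simulation gave 18.3%, autumn as the best change with a gain of 16 percentage points, and 34.6% after it.

For a neighbour flask charged with 200 mM of Z, L unchanged, I reckoned an exposure of 0.850 M·s, which was 1.74 times my exposure for the flask. Its exponent was 4.10, and the reckoning gave 59.6%. The simulated neighbour gave 56.3%, with 0% of the L charged as G.

The constants used here stand for no real mixture, and the outcome is calculated.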